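## Structural features

The target is a 2,3-dihydrobenzofuran: a benzene ring fused to a dihydrofuran ring, with the ring oxygen O1 on C7a and a side chain on C5, para to O1. C2 (R) and C3 (S) are neighbours and trans: C2 carries a 3-oxoprop-1-en-2-yl group (an α-substituted acrolein) and the benzylic C3 carries a 3-methylbutanoate. The third stereocentre (R) is remote: it is the benzylic carbinol carbon of the 1-(3-methylbutanoyloxy)ethyl group on C5, esterified by the same acid. The enal is a Michael acceptor and polymerises easily; both benzylic esters can ionise, and loss of the C3 acyloxy group together with the C2 hydrogen would aromatise the heterocycle to a benzofuran. The real difficulty is to set the trans C2/C3 pair in one absolute sense while the 2-methylene three-carbon branch is already oxygenated at its end, because a late allylic oxidation of a methyl group would compete with the more substituted allylic C2–H; the remote carbinol lies outside any substrate control. The key step uses the fact that C2 is bonded to O1, to C3 and to the central carbon of the branch: it is an allylic carbon that can arrive as the nucleophilic carbon of an allylide, bond first to an aldehyde carbon (the future C3) and then, with inversion, to the phenol oxygen. The stereochemical bookkeeping is consistent throughout: a trans oxirane opened with inversion at the allylic carbon gives the trans (2R,3S) ring, and the (2S,5S)-diol gives the (2R,5R)-thiolane by double inversion.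

## Logic of the disconnections

19 ⇒ 18. No skeletal bond is cut; the formyl C=O is taken back to the primary allylic C–OH. The enal is the most reactive group of 19 and is therefore made last, so no earlier intermediate holds a Michael acceptor. The forward step needs an oxidant selective for an allylic alcohol, which is easy because both benzylic oxygens of 18 are already acylated.

18 ⇒ 17. The O–H bond of the primary alcohol is exchanged for an O–Si bond. The silyl ether is the form in which the branch oxygen travels from 1 onward, so this costs no separate protection step. The forward step must cleave a primary tert-butyldiphenylsilyl ether without migration or loss of the two esters, which calls for buffered fluoride.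

17 ⇒ 16. Both acyl–O bonds are cut at once, because the two esters come from the same acid; one operation removes ten carbons. The C–O bonds at C3 and at the side-chain carbinol are not touched, so the forward acylation only has to reach two secondary benzylic hydroxyls.

16 ⇒ 15. The C–H bond at the side-chain carbinol is cut, and the remote stereocentre becomes an acetyl group. This removes the one centre the ring cannot control. The acetyl group is also useful earlier: it is present in 8 from the start and it tempers the para oxygen in the key step. The forward reduction must be reagent-controlled, must leave the 1,1-disubstituted alkene alone and must tolerate the free C3 hydroxyl.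

15 ⇒ 10 + 7 (key disconnection). The O1–C2 and C2–C3 bonds are cut. C2 leaves with its branch as an allylic nucleophile bound to a chiral sulfonium leaving group, and the other four ring atoms (O1, C7a, C3a, C3) form a protected salicylaldehyde. Forward, the path runs through 11, 12, 13 and 14. One operation builds the ring, two skeletal bonds and both ring stereocentres, and the branch arrives oxygenated. The demands are attack on one aldehyde face, the anti betaine, closure of 12 to 13 before the phenol silyl group can move to the alkoxide, and opening of the oxirane only at the allylic carbon. Two design choices answer them: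
- The phenol of 10 carries a triisopropylsilyl group, bulkier than the more common tert-butyldimethylsilyl group. Silyl transfer in 12 followed by direct displacement of the sulfide would invert C2 once instead of twice and give the cis ring.
- 7 is a tetrafluoroborate and not a halide, so the salt cannot revert to sulfide and allyl halide.

10 ⇒ 9 ⇒ 8. The O–Si bond and then the aryl–CHO bond are cut. The formyl group stands ortho to the phenol oxygen and the para position is taken by the acetyl group, so electrophilic formylation of 8 has one site only. The forward formylation must stop at monosubstitution.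

7 ⇒ 6 + 3. The S–CH2 bond is cut, giving a C2-symmetric sulfide and an allylic bromide. The two lone pairs of 6 are homotopic, so alkylation creates no sulfur stereocentre and one salt results. The forward step must overcome the hindrance of a 2,5-disubstituted thiolane.

3 ⇒ 2 ⇒ 1. The C–Br bond and then the O–Si bond are cut. 1 is a symmetric diol, so monosilylation is only a statistical problem. The allyl unit is symmetric about its central carbon, so direct and allylic displacement give the same bromide.

6 ⇒ 5 ⇒ 4. Both C–S bonds are cut back to a bis-electrophile, and then the two O–S bonds are cut back to 4. Each carbon is inverted once, so the (S,S) configuration of 4 becomes (R,R) in 6. The forward double displacement must outrun elimination at the secondary centres.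

## Other disconnections considered

Alternative 1: The cut is the C2–C3 bond, with C3 as a carbene carbon and C2 as an ether methylene.
- Forward key step: the diazoketone 1-[5-bromo-2-[2-methyl-2-(triethylsilyloxy)propoxy]phenyl]-1-diazo-4-methylpentan-2-one A1 would lose N2 on Rh2(S-PTTL)4 (a dirhodium tetracarboxylate of divalent rhodium). The aryl acyl carbenoid from A1 would insert into one O–CH2 C–H bond in a 1,5 fashion, and DBU would then epimerise the enolisable C3 to the trans ketone (2S,3S)-1-[5-bromo-2-[2-(triethylsilyloxy)propan-2-yl]-2,3-dihydrobenzofuran-3-yl]-3-methylbutan-1-one A2. A later Baeyer–Villiger oxidation of A2, in which secondary C3 migrates with retention in preference to the primary isobutyl group, would turn the ketone directly into the C3 3-methylbutanoate.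
- In favour: the chirality comes from a catalyst and not from a stoichiometric (if recoverable) sulfide, which is better than the chosen plan. The trans relationship is reached by thermodynamic equilibration, which is at least the equal of a kinetically controlled trans-oxirane formation. The C3 ester needs no separate acylation.
- Against: A2 is far from 19. The bromide must be converted to the acetyl group (for example with tributyl(1-ethoxyvinyl)stannane and Pd(PPh3)4, zerovalent palladium), reduced enantioselectively and acylated. The tertiary silyloxy carbon must be dehydrated toward a methyl group, where loss of the C2 hydrogen to a tetrasubstituted enol ether competes and would destroy C2. The new methyl group must then be oxidised with SeO2 although C2–H is also allylic. The insertion site is a methylene next to a quaternary carbon, and A1 is a diazo compound, a handling hazard the chosen route does not have.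
- Comparison: mechanistically both plans set one centre by reagent control and relay it to its neighbour. Structurally the chosen plan delivers the branch at the right oxidation level with the acetyl group in place. In step count the alternative needs roughly twice as many operations after its key step.

Alternative 2: The cut is the aryl ether bond O1–C7a.
- Forward key step: the erythro diol 1-[3-[(1S,2R)-1,2-dihydroxy-3-methylbut-3-enyl]-4-fluorophenyl]ethanone A3 would be deprotonated, and the C2 alkoxide of A3 would displace fluoride at the carbon para to the acetyl group (addition–elimination through a Meisenheimer intermediate, 5-exo closure). The product would be 1-[(2R,3S)-3-hydroxy-2-(prop-1-en-2-yl)-2,3-dihydrobenzofuran-5-yl]ethanone A4.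
- In favour: no stereocentre is touched in the ring closure, so fidelity is certain, and the closure is a favoured exo mode. On both counts it is better than the chosen plan, which relies on an inversion and a formally disfavoured endo opening. The benzylic alkoxide of A3 could only close a four-membered ring, so regiochemistry is as secure as in the chosen plan.
- Against: the stereochemical problem is only moved back. A3 is an erythro diol next to an isopropenyl group; it cannot come from syn-dihydroxylation of the easily made (E)-diene and needs a longer, reagent-controlled C–C bond construction. A single acetyl group is a modest activator for fluoride displacement, and the alkoxide base can enolise the methyl ketone. A4 lacks the branch oxygen, so a methyl group must later be oxidised with SeO2 in competition with the more substituted allylic C2–H, on a compound that already holds the labile benzylic esters.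
- Comparison: the number of steps after the key step is about equal (reduction, acylation, allylic oxidation). The steps before it are more numerous, and the late C–H oxidation is less certain than oxidation of a pre-installed allylic alcohol.

Alternative 3: The five-membered ring is derived from a chroman; the O1–C2 bond is formed by migration of the ring oxygen.
- Forward sequence: the chromene 1-(2,2-dimethyl-2H-chromen-6-yl)ethanone A5 would be made from 8 in two steps (O-propargylation and thermal rearrangement). A5 would be epoxidised with the enantiomer of [N,N'-bis(3,5-di-tert-butylsalicylidene)cyclohexane-1,2-diaminato]manganese chloride (trivalent manganese) that gives (3R,4R)-6-acetyl-3,4-epoxy-2,2-dimethylchroman A6. 3-Methylbutanoic acid would open the oxirane of A6 at benzylic C4 with inversion to (3R,4S)-6-acetyl-3-hydroxy-2,2-dimethylchroman-4-yl 3-methylbutanoate A7.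
- Forward key step: triflation of the C3 hydroxyl of A7 would trigger a 1,2-shift of the aryloxy oxygen from the quaternary carbon to C3 with inversion. Loss of a methyl proton from the tertiary cation would give (2R,3S)-5-acetyl-2-(prop-1-en-2-yl)-2,3-dihydrobenzofuran-3-yl 3-methylbutanoate A8.
- In favour: it is the shortest plan, about eight steps in all against twelve, which is better than the chosen plan. The absolute configuration comes from a very well-established catalytic epoxidation of exactly the substrate class of A5, also better. The C3 ester is installed during the opening of A6, which is equal or better.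
- Against: the key step is the least secure of all four. The trans-vicinal acyloxy group of A7 is ideally placed to participate through a 1,3-dioxolan-2-ylium ion. The ring oxygen is a weak migrating group because its lone pair is drawn into the para-acetyl arene. The tertiary cation can also lose the hydrogen on the new C2 to give a tetrasubstituted enol ether. Like A4, the product A8 lacks the branch oxygen, so a late methyl oxidation is needed.
- Comparison: better on step economy and on the source of chirality, but weaker on mechanism (three competing cationic pathways) and on structure (branch at the wrong oxidation level).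

Key step: step 8

Assumption: the (2R,5R)-thiolane is taken to give the (2S,3S)-oxirane, by analogy with the sense usual for benzyl- and allyl-type ylides of this sulfide; were it opposite, the sulfide branch would be run in the mirror-image series and nothing else would change.

## Route

Step 1
Reactants: 1 2-methylenepropane-1,3-diol
Product: 2 2-[(tert-butyldiphenylsilyloxy)methyl]prop-2-en-1-ol
Conditions: TBDPSCl (1 equiv), imidazole, DMF, 0 → 25 °C; 1 in threefold excess
Reagents that add atoms: tert-butyl(chloro)diphenylsilane, CC(C)(C)[Si](Cl)(c1ccccc1)c1ccccc1
Why: Statistical monosilylation of a symmetric diol used in excess; the bulky silyl chloride reacts more slowly with the mono-ether than with the diol, and the excess diol is washed out with water.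

Step 2
Reactants: 2 2-[(tert-butyldiphenylsilyloxy)methyl]prop-2-en-1-ol
Product: 3 [2-(bromomethyl)prop-2-enyloxy](tert-butyl)diphenylsilane
Conditions: CBr4, PPh3, CH2Cl2, 0 °C
Reagents that add atoms: tetrabromomethane, BrC(Br)(Br)Br
Why: Appel reaction: the alkoxyphosphonium ion is displaced by bromide under neutral conditions that leave the silyl ether alone; the allyl unit is symmetric, so direct and allylic displacement give the same bromide.

Step 3
Reactants: 4 (2S,5S)-hexane-2,5-diol
Product: 5 (2S,5S)-hexane-2,5-diyl dimethanesulfonate
Conditions: MsCl, Et3N, CH2Cl2, −10 → 0 °C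
Reagents that add atoms: methanesulfonyl chloride, CS(=O)(=O)Cl
Why: Sulfonylation at oxygen; no C–O bond is broken, so both centres stay S.

Step 4
Reactants: 5 (2S,5S)-hexane-2,5-diyl dimethanesulfonate
Product: 6 (2R,5R)-2,5-dimethylthiolane
Conditions: Na2S·9H2O, DMSO, 25 °C
Reagents that add atoms: sodium sulfide, [Na+].[Na+].[S-2]
Why: Double SN2 displacement by sulfide; each secondary mesylate is displaced with inversion, so (S,S) becomes (R,R), and the second displacement is a fast 5-exo-tet closure that outruns elimination in a dipolar aprotic solvent.

Step 5
Reactants: 6 (2R,5R)-2,5-dimethylthiolane; 3 [2-(bromomethyl)prop-2-enyloxy](tert-butyl)diphenylsilane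
Product: 7 (2R,5R)-1-[2-[(tert-butyldiphenylsilyloxy)methyl]prop-2-enyl]-2,5-dimethylthiolan-1-ium tetrafluoroborate
Conditions: NaBF4, CH2Cl2/H2O, 25 °C
Reagents that add atoms: sodium tetrafluoroborate, [Na+].F[B-](F)(F)F
Why: S-Alkylation of the sulfide by a reactive allylic bromide; bromide passes into the water layer and is replaced by non-nucleophilic tetrafluoroborate, which prevents dealkylation; the lone pairs of the C2-symmetric sulfide are homotopic, so a single salt forms.

Step 6
Reactants: 8 4-hydroxyacetophenone
Product: 9 5-acetyl-2-hydroxybenzaldehyde
Conditions: (CH2)6N4, CF3CO2H, 85 °C; then H2O, 25 °C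
Reagents that add atoms: hexamethylenetetramine, C1N2CN3CN1CN(C2)C3; water, O
Why: Duff formylation: an iminium ion from hexamethylenetetramine attacks ortho to the phenol (para is blocked), an internal hydride shift gives the benzylic iminium ion and water releases the aldehyde; the acetyl group deactivates the ring enough to favour monoformylation.

Step 7
Reactants: 9 5-acetyl-2-hydroxybenzaldehyde
Product: 10 5-acetyl-2-(triisopropylsilyloxy)benzaldehyde
Conditions: TIPSCl, imidazole, DMF, 25 °C
Reagents that add atoms: chlorotriisopropylsilane, CC(C)[Si](Cl)(C(C)C)C(C)C
Why: Imidazole-mediated silylation of an acidic phenol; the bulky triisopropylsilyl group is chosen because it resists premature loss and O-to-O transfer in the next step yet is still cleaved from an aryl oxygen by fluoride.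

Step 8
Reactants: 10 5-acetyl-2-(triisopropylsilyloxy)benzaldehyde; 7 (2R,5R)-1-[2-[(tert-butyldiphenylsilyloxy)methyl]prop-2-enyl]-2,5-dimethylthiolan-1-ium tetrafluoroborate
Product: 15 1-[(2R,3S)-2-[3-(tert-butyldiphenylsilyloxy)prop-1-en-2-yl]-3-hydroxy-2,3-dihydrobenzofuran-5-yl]ethanone, via sulfonium allylide 11 (not isolated), via anti betaine 12 (not isolated), via trans vinyl epoxide 13 (not isolated), via cesium epoxy phenoxide 14 (not isolated)
Conditions: EtN=P(NMe2)2–N=P(NMe2)3 (P2-Et), CH2Cl2, −78 °C; then DMF, CsF, 0 → 25 °C; H2O
Reagents that add atoms: none
Why: The phosphazene base removes an allylic S–CH2 proton of 7 (far more acidic than the methyl ketone) to give allylide 11, which adds through its α-carbon to the aldehyde of 10; anti betaine 12 then closes by 3-exo-tet displacement of the thiolane to trans vinyl epoxide 13, a sulfur-ylide epoxidation of the Corey–Chaykovsky type with a chiral sulfide. CsF then cleaves only the aryl O–Si bond, because the acetyl-stabilised phenoxide leaves silicon far more readily than a primary alkoxide, and gives 14. The phenoxide opens the oxirane at the allylic carbon with inversion in a 5-endo-tet closure of the dihydrofuran ring, for which the closest known reaction type is the base-mediated cyclisation of 2-(oxiranyl)phenols to 2,3-dihydrobenzofuran-3-ols; attack at the benzylic carbon would be a strained 4-exo closure and SN2' attack would need a seven-membered ring. C3 is set in the C–C bond formation, where the C2-symmetric 2,5-dimethylthiolane fixes the ylide conformation and shields one of its faces so that one aldehyde face is attacked. C2 is set relative to C3: the anti betaine gives the trans oxirane and the stereospecific inversion then gives the trans (2R,3S) ring. The step needs aldehyde over ketone selectivity (intrinsic electrophilicity at −78 °C), α over γ attack and trans over cis oxirane, the last two favoured by the substituent on the central allyl carbon as in 2-methylallyl ylides. It also needs closure of 12 before silyl transfer, which the bulky triisopropylsilyl group secures, since transfer followed by direct displacement of the sulfonium group by phenoxide would give the cis ring. The para-acetyl group tempers the phenoxide, so ionisation of the benzylic C–O bond to an ortho-quinone methide, which would scramble C3, is disfavoured.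

Step 9
Reactants: 15 1-[(2R,3S)-2-[3-(tert-butyldiphenylsilyloxy)prop-1-en-2-yl]-3-hydroxy-2,3-dihydrobenzofuran-5-yl]ethanone
Product: 16 (2R,3S)-2-[3-(tert-butyldiphenylsilyloxy)prop-1-en-2-yl]-5-[(1R)-1-hydroxyethyl]-2,3-dihydrobenzofuran-3-ol
Conditions: RuCl[(R,R)-TsDPEN](p-cymene) (cat.), HCO2H/Et3N (1:5, amine-rich), EtOAc, 30 °C
Reagents that add atoms: none
Why: Noyori-type asymmetric transfer hydrogenation of an aryl methyl ketone; the (R,R)-ligand directs outer-sphere hydride delivery to the Si face and gives the (R)-carbinol by reagent control, independent of the remote ring centres. No borane is present, so the 1,1-disubstituted alkene cannot be hydroborated and the free C3 hydroxyl consumes no reagent; the amine-rich formate medium stays basic, so the benzylic C3 hydroxyl is not ionised.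

Step 10
Reactants: 16 (2R,3S)-2-[3-(tert-butyldiphenylsilyloxy)prop-1-en-2-yl]-5-[(1R)-1-hydroxyethyl]-2,3-dihydrobenzofuran-3-ol
Product: 17 (1R)-1-[(2R,3S)-2-[3-(tert-butyldiphenylsilyloxy)prop-1-en-2-yl]-3-(3-methylbutanoyloxy)-2,3-dihydrobenzofuran-5-yl]ethyl 3-methylbutanoate
Conditions: (Me2CHCH2CO)2O, Et3N, DMAP (cat.), CH2Cl2, 0 → 25 °C
Reagents that add atoms: 3-methylbutanoic anhydride, CC(C)CC(=O)OC(=O)CC(C)C
Why: DMAP-catalysed acylation of both secondary benzylic hydroxyls through the N-acylpyridinium ion; no C–O bond at a stereocentre is broken, so all three configurations are retained.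

Step 11
Reactants: 17 (1R)-1-[(2R,3S)-2-[3-(tert-butyldiphenylsilyloxy)prop-1-en-2-yl]-3-(3-methylbutanoyloxy)-2,3-dihydrobenzofuran-5-yl]ethyl 3-methylbutanoate
Product: 18 (1R)-1-[(2R,3S)-2-(3-hydroxyprop-1-en-2-yl)-3-(3-methylbutanoyloxy)-2,3-dihydrobenzofuran-5-yl]ethyl 3-methylbutanoate
Conditions: Bu4NF, AcOH (1:1), THF, 0 → 25 °C
Reagents that add atoms: none
Why: Fluoride-induced cleavage of the Si–O bond, driven by the strong Si–F bond; acetic acid protonates the alkoxide as it forms, so the esters neither migrate nor cleave and the benzylic C3 ester is not eliminated.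

Step 12
Reactants: 18 (1R)-1-[(2R,3S)-2-(3-hydroxyprop-1-en-2-yl)-3-(3-methylbutanoyloxy)-2,3-dihydrobenzofuran-5-yl]ethyl 3-methylbutanoate
Product: 19 (1R)-1-[(2R,3S)-3-(3-methylbutanoyloxy)-2-(3-oxoprop-1-en-2-yl)-2,3-dihydrobenzofuran-5-yl]ethyl 3-methylbutanoate
Conditions: MnO2 (activated, excess), CH2Cl2, 25 °C
Reagents that add atoms: none
Why: Selective oxidation of a primary allylic alcohol to the enal on the MnO2 surface without over-oxidation; the neutral heterogeneous conditions spare the benzylic esters, and no other oxidisable hydroxyl remains.

## Compound list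

1 | 2-methylenepropane-1,3-diol | C=C(CO)CO | starting material
2 | 2-[(tert-butyldiphenylsilyloxy)methyl]prop-2-en-1-ol | C=C(CO)CO[Si](c1ccccc1)(c1ccccc1)C(C)(C)C | intermediate
3 | [2-(bromomethyl)prop-2-enyloxy](tert-butyl)diphenylsilane | C=C(CBr)CO[Si](c1ccccc1)(c1ccccc1)C(C)(C)C | intermediate
4 | (2S,5S)-hexane-2,5-diol | C[C@H](O)CC[C@H](C)O | starting material
5 | (2S,5S)-hexane-2,5-diyl dimethanesulfonate | C[C@H](OS(C)(=O)=O)CC[C@H](C)OS(C)(=O)=O | intermediate
6 | (2R,5R)-2,5-dimethylthiolane | C[C@@H]1CC[C@@H](C)S1 | intermediate
7 | (2R,5R)-1-[2-[(tert-butyldiphenylsilyloxy)methyl]prop-2-enyl]-2,5-dimethylthiolan-1-ium tetrafluoroborate | C[C@@H]1CC[C@@H](C)[S+]1CC(=C)CO[Si](c1ccccc1)(c1ccccc1)C(C)(C)C.F[B-](F)(F)F | intermediate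
8 | 4-hydroxyacetophenone | CC(=O)c1ccc(O)cc1 | starting material
9 | 5-acetyl-2-hydroxybenzaldehyde | CC(=O)c1ccc(O)c(C=O)c1 | intermediate
10 | 5-acetyl-2-(triisopropylsilyloxy)benzaldehyde | CC(=O)c1ccc(O[Si](C(C)C)(C(C)C)C(C)C)c(C=O)c1 | intermediate
11 | 2-[(tert-butyldiphenylsilyloxy)methyl]-1-[(2R,5R)-2,5-dimethylthiolan-1-ium-1-yl]prop-2-en-1-ide (sulfonium allylide) | C[C@@H]1CC[C@@H](C)[S+]1[CH-]C(=C)CO[Si](c1ccccc1)(c1ccccc1)C(C)(C)C | intermediate (not isolated)
12 | (1S,2R)-1-[5-acetyl-2-(triisopropylsilyloxy)phenyl]-3-[(tert-butyldiphenylsilyloxy)methyl]-2-[(2R,5R)-2,5-dimethylthiolan-1-ium-1-yl]but-3-en-1-olate (anti betaine) | C=C(CO[Si](c1ccccc1)(c1ccccc1)C(C)(C)C)[C@@H]([S+]1[C@H](C)CC[C@H]1C)[C@@H]([O-])c1cc(C(C)=O)ccc1O[Si](C(C)C)(C(C)C)C(C)C | intermediate (not isolated)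
13 | 1-[3-[(2S,3S)-3-[3-(tert-butyldiphenylsilyloxy)prop-1-en-2-yl]oxiran-2-yl]-4-(triisopropylsilyloxy)phenyl]ethanone | C=C(CO[Si](c1ccccc1)(c1ccccc1)C(C)(C)C)[C@@H]1O[C@H]1c1cc(C(C)=O)ccc1O[Si](C(C)C)(C(C)C)C(C)C | intermediate (not isolated)
14 | cesium 4-acetyl-2-[(2S,3S)-3-[3-(tert-butyldiphenylsilyloxy)prop-1-en-2-yl]oxiran-2-yl]phenolate | C=C(CO[Si](c1ccccc1)(c1ccccc1)C(C)(C)C)[C@@H]1O[C@H]1c1cc(C(C)=O)ccc1[O-].[Cs+] | intermediate (not isolated)
15 | 1-[(2R,3S)-2-[3-(tert-butyldiphenylsilyloxy)prop-1-en-2-yl]-3-hydroxy-2,3-dihydrobenzofuran-5-yl]ethanone | C=C(CO[Si](c1ccccc1)(c1ccccc1)C(C)(C)C)[C@H]1Oc2ccc(C(C)=O)cc2[C@@H]1O | intermediate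
16 | (2R,3S)-2-[3-(tert-butyldiphenylsilyloxy)prop-1-en-2-yl]-5-[(1R)-1-hydroxyethyl]-2,3-dihydrobenzofuran-3-ol | C=C(CO[Si](c1ccccc1)(c1ccccc1)C(C)(C)C)[C@H]1Oc2ccc([C@@H](C)O)cc2[C@@H]1O | intermediate
17 | (1R)-1-[(2R,3S)-2-[3-(tert-butyldiphenylsilyloxy)prop-1-en-2-yl]-3-(3-methylbutanoyloxy)-2,3-dihydrobenzofuran-5-yl]ethyl 3-methylbutanoate | C=C(CO[Si](c1ccccc1)(c1ccccc1)C(C)(C)C)[C@H]1Oc2ccc([C@@H](C)OC(=O)CC(C)C)cc2[C@@H]1OC(=O)CC(C)C | intermediate
18 | (1R)-1-[(2R,3S)-2-(3-hydroxyprop-1-en-2-yl)-3-(3-methylbutanoyloxy)-2,3-dihydrobenzofuran-5-yl]ethyl 3-methylbutanoate | C=C(CO)[C@H]1Oc2ccc([C@@H](C)OC(=O)CC(C)C)cc2[C@@H]1OC(=O)CC(C)C | intermediate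
19 | (1R)-1-[(2R,3S)-3-(3-methylbutanoyloxy)-2-(3-oxoprop-1-en-2-yl)-2,3-dihydrobenzofuran-5-yl]ethyl 3-methylbutanoate | C=C(C=O)[C@H]1Oc2ccc([C@@H](C)OC(=O)CC(C)C)cc2[C@@H]1OC(=O)CC(C)C | target

## Step count and least certain steps

Total: 12 steps. Longest linear sequence: 8 steps (1 → 2 → 3 → 7 → 15 → 16 → 17 → 18 → 19; the branch from 4 through 5, 6 and 7 is equally long, and the branch from 8 has 7 steps).

Step 8 (key step). The most likely failures are:
- poor facial selectivity of the allylide, or erosion of the trans preference when the betaine forms;
- silyl transfer from the phenol oxygen to the betaine alkoxide, which would lead to the cis ring;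
- slow opening of the oxirane by the deactivated phenoxide, giving time for ionisation at the benzylic carbon.

The fallback abandons the ylide and uses known reactions only. It sets out from 3 and 10. An Arbuzov reaction of 3 with P(OEt)3 would give diethyl [2-[(tert-butyldiphenylsilyloxy)methyl]prop-2-enyl]phosphonate F1. Its anion (LiN(SiMe3)2, THF, −78 °C) would olefinate 10 in a Horner–Wadsworth–Emmons reaction to 1-[3-[(1E)-3-[(tert-butyldiphenylsilyloxy)methyl]buta-1,3-dienyl]-4-(triisopropylsilyloxy)phenyl]ethanone F2. Shi epoxidation with the enantiomer of the D-fructose-derived ketone and Oxone (2KHSO5·KHSO4·K2SO4) buffered with K2CO3 should select the trans-disubstituted styrenyl double bond over the 1,1-disubstituted one; that ketone enantiomer is the one expected to give (S,S)-oxides from trans-disubstituted styrenes. The fallback comes back to the route at 13, now isolated, which CsF in DMF would convert to 15 as in step 8.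

Step 9. The most likely failures are slow turnover with the electron-rich ketone in the amine-rich medium, incomplete facial selectivity, or reversible dehydrogenation at the free C3 carbinol by the ruthenium hydride, which would erode the ring stereochemistry. The fallback changes the order of events and the reductant. It sets out from 15, which would be acylated first (3-methylbutanoic anhydride, DMAP) to (2R,3S)-5-acetyl-2-[3-(tert-butyldiphenylsilyloxy)prop-1-en-2-yl]-2,3-dihydrobenzofuran-3-yl 3-methylbutanoate F3. Corey–Bakshi–Shibata reduction with the (S)-methyl oxazaborolidine and catecholborane in toluene at −78 °C, which does not hydroborate the alkene, would give (2R,3S)-2-[3-(tert-butyldiphenylsilyloxy)prop-1-en-2-yl]-5-[(1R)-1-hydroxyethyl]-2,3-dihydrobenzofuran-3-yl 3-methylbutanoate F4. A second acylation would return to the route at 17.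

Step 5. The most likely failure is incomplete or reversible alkylation of the hindered sulfide, with a salt that is hard to free from starting materials. The fallback changes the electrophile and bypasses 3. It sets out from 2 and 6: Tf2O and 2,6-lutidine in CH2Cl2 at −78 °C would give 2-[(tert-butyldiphenylsilyloxy)methyl]prop-2-enyl trifluoromethanesulfonate F5 in the flask. 6 would trap it irreversibly as (2R,5R)-1-[2-[(tert-butyldiphenylsilyloxy)methyl]prop-2-enyl]-2,5-dimethylthiolan-1-ium trifluoromethanesulfonate F6. Deprotonation of F6 in step 8 gives the same ylide, so the fallback rejoins the route at 11.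

Step 12. The most likely failure is sluggish surface oxidation, because the alcohol is allylic only to a 1,1-disubstituted alkene, with conjugate addition or polymerisation of the enal on long contact. The fallback sets out from 18 and returns at 19. It replaces the heterogeneous oxidant by a homogeneous oxoammonium oxidation (TEMPO (cat.), PhI(OAc)2, CH2Cl2, 25 °C), which acts by hydride abstraction from the carbinol carbon and is selective for primary alcohols. This fallback makes no new compound, F0.

## Further compounds

F1 | step 8 | diethyl [2-[(tert-butyldiphenylsilyloxy)methyl]prop-2-enyl]phosphonate | C=C(CP(=O)(OCC)OCC)CO[Si](c1ccccc1)(c1ccccc1)C(C)(C)C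
F2 | step 8 | 1-[3-[(1E)-3-[(tert-butyldiphenylsilyloxy)methyl]buta-1,3-dienyl]-4-(triisopropylsilyloxy)phenyl]ethanone | C=C(CO[Si](c1ccccc1)(c1ccccc1)C(C)(C)C)/C=C/c1cc(C(C)=O)ccc1O[Si](C(C)C)(C(C)C)C(C)C
F3 | step 9 | (2R,3S)-5-acetyl-2-[3-(tert-butyldiphenylsilyloxy)prop-1-en-2-yl]-2,3-dihydrobenzofuran-3-yl 3-methylbutanoate | C=C(CO[Si](c1ccccc1)(c1ccccc1)C(C)(C)C)[C@H]1Oc2ccc(C(C)=O)cc2[C@@H]1OC(=O)CC(C)C
F4 | step 9 | (2R,3S)-2-[3-(tert-butyldiphenylsilyloxy)prop-1-en-2-yl]-5-[(1R)-1-hydroxyethyl]-2,3-dihydrobenzofuran-3-yl 3-methylbutanoate | C=C(CO[Si](c1ccccc1)(c1ccccc1)C(C)(C)C)[C@H]1Oc2ccc([C@@H](C)O)cc2[C@@H]1OC(=O)CC(C)C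
F5 | step 5 | 2-[(tert-butyldiphenylsilyloxy)methyl]prop-2-enyl trifluoromethanesulfonate | C=C(COS(=O)(=O)C(F)(F)F)CO[Si](c1ccccc1)(c1ccccc1)C(C)(C)C
F6 | step 5 | (2R,5R)-1-[2-[(tert-butyldiphenylsilyloxy)methyl]prop-2-enyl]-2,5-dimethylthiolan-1-ium trifluoromethanesulfonate | C[C@@H]1CC[C@@H](C)[S+]1CC(=C)CO[Si](c1ccccc1)(c1ccccc1)C(C)(C)C.[O-]S(=O)(=O)C(F)(F)F
F0 | step 12 | none | none
A1 | alternative 1 | 1-[5-bromo-2-[2-methyl-2-(triethylsilyloxy)propoxy]phenyl]-1-diazo-4-methylpentan-2-one | CC(C)CC(=O)C(=[N+]=[N-])c1cc(Br)ccc1OCC(C)(C)O[Si](CC)(CC)CC
A2 | alternative 1 | (2S,3S)-1-[5-bromo-2-[2-(triethylsilyloxy)propan-2-yl]-2,3-dihydrobenzofuran-3-yl]-3-methylbutan-1-one | CC(C)(O[Si](CC)(CC)CC)[C@H]1Oc2ccc(Br)cc2[C@@H]1C(=O)CC(C)C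
A3 | alternative 2 | 1-[3-[(1S,2R)-1,2-dihydroxy-3-methylbut-3-enyl]-4-fluorophenyl]ethanone | C=C(C)[C@@H](O)[C@@H](O)c1cc(C(C)=O)ccc1F
A4 | alternative 2 | 1-[(2R,3S)-3-hydroxy-2-(prop-1-en-2-yl)-2,3-dihydrobenzofuran-5-yl]ethanone | C=C(C)[C@H]1Oc2ccc(C(C)=O)cc2[C@@H]1O
A5 | alternative 3 | 1-(2,2-dimethyl-2H-chromen-6-yl)ethanone | CC(=O)c1ccc2OC(C)(C)C=Cc2c1
A6 | alternative 3 | (3R,4R)-6-acetyl-3,4-epoxy-2,2-dimethylchroman | CC(=O)c1ccc2OC(C)(C)[C@@H]3O[C@@H]3c2c1
A7 | alternative 3 | (3R,4S)-6-acetyl-3-hydroxy-2,2-dimethylchroman-4-yl 3-methylbutanoate | CC(C)CC(=O)O[C@H]1c2cc(C(C)=O)ccc2OC(C)(C)[C@@H]1O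
A8 | alternative 3 | (2R,3S)-5-acetyl-2-(prop-1-en-2-yl)-2,3-dihydrobenzofuran-3-yl 3-methylbutanoate | C=C(C)[C@H]1Oc2ccc(C(C)=O)cc2[C@@H]1OC(=O)CC(C)C
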